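At early times ring closure, dimerisation and the protic impurity draw on the starting material at its charge concentration, and the contest between ring closure and dimerisation shifts as the starting material thins out.

common to all: starting material 1.5 M; protic impurity 0.0300 M

| run | time |
|---|---|
| Friday's | 1.5 h |
| Tuesday's | 3.0 h |
| Wednesday's | 6.0 h |

    starting material → ring (k1 = 0.014 min⁻¹)
    2 starting material → open dimer (k2 = 0.0069 M⁻¹ min⁻¹)
    starting material + protic impurity → quenched substrate (k3 = 0.37 M⁻¹ min⁻¹)
    crystals ⇌ ring, rate k4*(cs4 - [ring]) while solid is left; crystals form when [ring] > cs4 (cs4 = 0.30 M, k4 = 0.44 min⁻¹)

- in percentages every species weighs as the starting material in it: one open dimer counts as two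
- for ring the crystals are counted in
- where a step has two of a species, its rate is k times that concentration squared, and two are used at each turn
- as a solid, counted per litre of solution: crystals
- run time (Friday's): 1.5 h

1. which of these there is most of at the end, counted by the starting material in it, Friday's (starting material / ring / open dimer)
2. which of these there is most of at the end, counted by the starting material in it, Tuesday's (starting material / ring / open dimer)
3. which of these there is most of at the end, counted by the starting material in it, Wednesday's (starting material / ring / open dimer)
4. the largest of these amounts at the end, in percent of the starting material charged, Friday's
5. the largest of these amounts at the end, in percent of the starting material charged, Tuesday's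
6. the largest of these amounts at the end, in percent of the starting material charged, Wednesday's

1. The protic impurity meets the starting material with a pseudo-first-order half-life of 1.25 min, shorter than the 0.83 h of ring closure, so it acts first. Its charge removes 2.00% of the starting material, and 98.0% remains for the other two paths.

2. Crystals are counted as ring, and no arrow leads onward from either, so crystallisation only moves material within that count.

3. Ring closure is first order and dimerisation second order. Between these two paths, the selectivity towards ring is k(ring) / (k(ring) + 2 k(dimer) c(starting material)).

4. Two extreme flasks can be solved in the head. With c(starting material) held at the charge, the share is 40.3%, and open dimer leads. In the dilute limit, the share tends to 100%.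

5. The real flask passes through each concentration once on its way down, so the curve can be replaced by its mean. The share at the midpoint, 0.750 M, is 57.5%, and this is taken as the mean ring share. The curve bows downward, so this value lies below the true mean, and the average of the two ends, 70.2%, lies above it. Ring at full conversion of the starting material therefore lies between 56.3% and 68.8%, ahead of open dimer.

6. The same mean gives a first-order constant of 0.0244 min⁻¹. My reckoning leaves 11.2% of the starting material in Friday's flask and gives 49.9% ring there, ahead of open dimer at 36.9%. It gives 55.6% ring in Tuesday's flask and 56.3% in Wednesday's.

The forecast, reasoning that “the crystallisation step drops out”, names ring, ring and ring, at 48.2%, 57.3% and 60.3% for Friday's, Tuesday's and Wednesday's.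

The simulation gives ring as the largest amount in each flask: 48.1% on Friday's, 57.3% on Tuesday's and 60.3% on Wednesday's.

In a flask like Wednesday's but charged with 0.38 M of starting material, the mean ring share rises to 84.2%. After the loss to the protic impurity this predicts 77.6% ring, and that flask reads 78.5% at 6.00 h. Wednesday's flask, at 6.00 h, still holds 0.26% of its starting material. The mean share applied to the 98.0% spared by the protic impurity gives 56.3%, which is 4.2 percentage points under the ring found in Wednesday's flask at ten times the time. That longer wait changes little: open dimer stands at 37.5%, crystals go from 40.3% to 40.5%, and ring goes from 60.3% to 60.5% at 60.0 h.

(The numbers of this flask are invented; the rest is arithmetic.)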